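## The problem

The target is a diaryl ether of two different, heavily substituted benzene rings and has no stereocentre, so the whole difficulty is regiochemistry and chemoselectivity. Ring A is an olivetolic acid (C1 carboxyl, C2 pentyl, C4 and C6 hydroxyls) whose fifth substituent, the bridging oxygen at C3, lies between the pentyl chain and the C4 hydroxyl. Ring B is a methyl benzoate (C1') with the ether oxygen at C2', a methoxy group at C4' and a pentanoyl ketone at C6'. The ether bond therefore joins an electron-rich phenol with two ortho substituents to a carbon next to the ring B carboxyl, and the two carboxyl groups (free acid on ring A, methyl ester on ring B) must stay distinguishable to the end. The ring A acid is a β-resorcylic acid that decarboxylates readily in acid or on heating. The ortho keto ester of ring B can close to a cyclic pseudo-ester or, with base, contract to an indane-1,3-dione. The enabling feature is that same ortho pair: the C1' ester and the C6' ketone are what methanol makes from a 3-butylidenephthalide, an enol lactone that forms from a 2-iodobenzoic acid and pent-1-yne, so the ring B carboxyl can act first as the ring-closing nucleophile and only afterwards become the ester.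

## Retrosynthesis

**18 back to 16.** The C4 and C6 hydroxyls of target 18 are masked as benzyl ethers in 17, and the ring A carboxyl of 17 is taken back to the aldehyde of 16. Benzyl is preferred to acid-labile groups because the last step must not expose the β-resorcylic acid to acid. An aldehyde is preferred to a second ester because it needs no protecting group, cannot be confused with the ring B methyl ester, and is inert to the copper, palladium and methoxide steps. The forward reactions are a buffered aldehyde oxidation and a neutral hydrogenolysis.

**16 back to 15.** Cutting the ester C–O bond of 16 and reconnecting the carboxyl oxygen to the ketone carbon gives enol lactone 15. This merges the two ortho carbonyl groups of ring B into one unit that already has the ketone carbon at the right oxidation level. The forward reaction is a catalytic opening with methoxide that must stop at the keto ester.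

**15 back to 12 and 13 (key disconnection).** The C6'–C(acyl) bond and the lactone C–O bond of 15 are cut together, leading to 2-iodobenzoic acid 12 and pent-1-yne 13. Against an acylation of ring B, this cut uses the carboxyl as an internal nucleophile and sets the chain length with a commercial alkyne. The forward step must couple at C6' and then close in the 5-exo sense through alkynyl acid 14.

**12 back to 8 and 11.** The C2'–O bond is cut to give ring A phenol 8 and the symmetrical diiodo acid 11. The neighbouring option, forming the ether first and iodinating C6' afterwards, is rejected: once the ether exists both rings are resorcinol-type ethers whose free positions (C5 of ring A, C3' and C5' of ring B) are far more nucleophilic than C6', which is meta to both ring B oxygens. In 11 the iodine is already in place and the ortho carboxylate activates the C–I bond towards copper. The forward reaction has to stop after one of the two equivalent C–I bonds.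

**11 back to 9.** Both C–I bonds of 11 are cut to give 4-methoxybenzoic acid 9. The two positions ortho to the carboxyl are equivalent and are reached by carboxylate-directed C–H iodination through mono-iodide 10, on a ring deactivated by its carboxyl group.

**8 back to 1.** The formyl group of 8 is removed to give phenol 6, whose hydroxyl comes from Baeyer–Villiger oxidation of aldehyde 4 through formate 5; 4 is the dibenzyl ether of aldehyde 3, the formylation product of olivetol 1 by way of iminium salt 2. The two positions of 1 next to the pentyl chain are thus used in turn: the first formyl group becomes the C3 oxygen, the second (introduced via iminium salt 7) becomes the carboxyl carbon. Both formylations occur at a position ortho to one oxygen and para to another, which is the normal site for resorcinol derivatives, so no regiochemical question is left open.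

## Roads not taken

**Alternative 1:** Ring A would be cut at C1–C2 and traced to the open-chain diketo-dioxinone A1, which carries the ring B aryloxy group on the carbon between its two ketones. Mild base and then acid would close A1 by aldol addition of the dioxinone α-carbon to the pentyl ketone and dehydration, giving the salicylate acetonide A2. Its merit is real: all ring A substituents are placed by carbonyl chemistry, the C4 hydroxyl emerges free, and neither a hindered Ullmann coupling nor benzyl groups are needed, which is better than the chosen plan in protecting-group economy. Its weak points are the making of A1, which needs a C–O bond from a hindered, hydrogen-bonded salicylate phenol to a carbon flanked by two carbonyl groups, and the presence of four ketone carbonyls in A1, among which the ring B pentanoyl group is a competing aldol partner. Opening the acetonide of A2 to the free acid also calls for hydroxide or heat, which endangers the ring B keto ester. The chosen plan sets against this that every step is a known reaction type on a stable aromatic substrate and that the ring B ketone does not exist until the penultimate stage of ring B chemistry.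

**Alternative 2:** Ring A would be cut at C2–C3 and C1–C6 and assembled by an Alder–Rickert sequence: the aryloxy silyloxy diene A3 and benzyl oct-2-ynoate A4 would be heated to about 160 to 200 °C, and the bicyclic adduct would lose ethylene to give the fully substituted benzoate A5. The polarisation of A3 matches that of A4, so the regiochemistry of all six ring A positions would be fixed in one step, a clear advantage over two successive formylations. Against it stand the preparation of A3, which requires an aryloxy group next to the carbonyl of a vinylogous ester and a kinetically formed silyl dienol ether, the heat needed for cycloaddition and retro-cycloaddition on a substrate with a silyl enol ether and a ketal, and the need to carry the ring B ketone as a ketal from the start and release it with acid later. The step count would be no shorter, and the chosen plan runs all its bond-forming steps at or below 90 °C with the ketone masked in the lactone.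

**Alternative 3:** Ring B would be cut at C1'–C2' and C5'–C6' and formed by Diels–Alder reaction of the aryloxy pyrone A6 with the ketal-bearing ynoate A7, followed by loss of CO2 to give A8. Here the diaryl ether oxygen would be attached by addition–elimination on a pyrone and not by copper on a crowded aryl iodide. This is the one respect in which this road is cleaner than the chosen one, which has to accept a statistical mono-coupling on a diiodide. The polarisation of A6 and A7 is also matched. Its weaknesses are the dienophile, whose reacting carbon carries a quaternary ketal centre, the high temperature this implies, the lability of the acyl-like aryloxy–pyrone bond of A6 towards nucleophiles, and three benzyl groups plus a ketal to remove from A8. Ring A would still have to be built as an ester-protected phenol by a sequence as long as steps 1 to 4. The chosen plan answers with a ring B partner made in one step from a commodity acid and with a shorter end game.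

Key step: step 7

Assumption: the target is taken as the open-chain keto ester drawn, not as its cyclic 3-methoxyphthalide (pseudo-ester) tautomer.

## Route

Step 1
Reactants: 1 olivetol (5-pentylbenzene-1,3-diol)
Product: 3 2,4-dihydroxy-6-pentylbenzaldehyde, via iminium chloride 2 (not isolated)
Conditions: POCl3, DMF, 0 °C to rt; then H2O, 50 °C
Reagents that add atoms: N,N-dimethylformamide CN(C)C=O (formyl carbon); water O (carbonyl oxygen)
Why: Vilsmeier–Haack formylation; the chloroiminium ion attacks the resorcinol position that is ortho to one hydroxyl and para to the other (next to the pentyl chain), not the position between the hydroxyls, as is usual for 5-alkylresorcinols, and warm water hydrolyses iminium salt 2.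

Step 2
Reactants: 3 2,4-dihydroxy-6-pentylbenzaldehyde
Product: 4 2,4-bis(benzyloxy)-6-pentylbenzaldehyde
Conditions: BnBr (2.5 equiv), K2CO3, DMF, 60 °C
Reagents that add atoms: benzyl bromide BrCc1ccccc1
Why: Williamson ether synthesis; the hydrogen-bonded C2 hydroxyl needs the excess of halide and gentle heating, and benzyl survives every later step and is removed at the end without acid.

Step 3
Reactants: 4 2,4-bis(benzyloxy)-6-pentylbenzaldehyde
Product: 6 2,4-bis(benzyloxy)-6-pentylphenol, via aryl formate 5 (not isolated)
Conditions: mCPBA, CH2Cl2, 0 °C to rt; then K2CO3 (cat.), MeOH, rt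
Reagents that add atoms: 3-chloroperoxybenzoic acid O=C(OO)c1cccc(Cl)c1
Why: Baeyer–Villiger (Dakin-type) oxidation; the electron-rich, di-ortho-substituted aryl group migrates in preference to hydrogen, the formate shields the new phenol from the peracid, and catalytic K2CO3 then passes the formyl group to methanol.

Step 4
Reactants: 6 2,4-bis(benzyloxy)-6-pentylphenol
Product: 8 4,6-bis(benzyloxy)-3-hydroxy-2-pentylbenzaldehyde, via iminium chloride 7 (not isolated)
Conditions: POCl3, DMF, 0 to 60 °C; then H2O, 60 °C
Reagents that add atoms: N,N-dimethylformamide CN(C)C=O (formyl carbon); water O (carbonyl oxygen)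
Why: Vilsmeier–Haack formylation; attack should occur at the one position that is para to a benzyloxy group and ortho to the other (next to the pentyl chain), as in 1,2,4-trialkoxybenzenes, while the site between the two benzyloxy groups is the disfavoured 2-position of a resorcinol diether and the hydroxyl is meta to both sites; any O-formyl group is lost in the aqueous hydrolysis of 7.

Step 5
Reactants: 9 4-methoxybenzoic acid
Product: 11 2,6-diiodo-4-methoxybenzoic acid, via mono-iodo acid 10 (not isolated)
Conditions: NIS (3 equiv), [Cp*Ir(H2O)3]SO4 (3 mol %), (CF3)2CHOH, 40 °C
Reagents that add atoms: N-iodosuccinimide O=C1CCC(=O)N1I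
Why: Carboxylate-directed ortho C–H iodination of a benzoic acid; the carboxylate binds the trivalent iridium centre, cyclometalation and reaction of the iridacycle with NIS give 10, and the second ortho position then reacts in the same way, while the carboxyl-deactivated ring should resist undirected iodination next to the methoxy group.

Step 6
Reactants: 8 4,6-bis(benzyloxy)-3-hydroxy-2-pentylbenzaldehyde; 11 2,6-diiodo-4-methoxybenzoic acid (2 equiv)
Product: 12 2-[4,6-bis(benzyloxy)-3-formyl-2-pentylphenoxy]-6-iodo-4-methoxybenzoic acid
Conditions: CuI (10 mol %), picolinic acid (20 mol %), K3PO4, DMSO, 90 °C; then aq HCl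
Reagents that add atoms: none
Why: Ullmann diaryl ether condensation, helped by the ortho carboxylate and by the CuI–picolinic acid system suited to hindered phenols; phenol 8 is the limiting partner and the twofold excess of 11 should hold the reaction at substitution of one C–I bond, the surplus 11 being recovered.

Step 7
Reactants: 12 2-[4,6-bis(benzyloxy)-3-formyl-2-pentylphenoxy]-6-iodo-4-methoxybenzoic acid; 13 pent-1-yne (3 equiv)
Product: 15 4,6-bis(benzyloxy)-3-{[(1Z)-1-butylidene-6-methoxy-3-oxo-1,3-dihydro-2-benzofuran-4-yl]oxy}-2-pentylbenzaldehyde, via alkynyl acid 14 (not isolated)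
Conditions: PdCl2(PPh3)2 (5 mol %), CuI (10 mol %), Et3N, DMF, sealed tube, 60 °C
Reagents that add atoms: none
Why: Zerovalent palladium, formed in the flask from PdCl2(PPh3)2, inserts into the C6'–I bond of the triethylammonium salt of 12, the copper acetylide made from 13, CuI and Et3N transmetalates, and reductive elimination gives alkynyl acid 14 (Sonogashira coupling). The carboxylate oxygen of 14 then adds anti across the metal-coordinated triple bond at the aryl-bearing carbon, and protonation of the vinyl–metal bond releases the enol lactone. The closest known reaction type is the palladium–copper heteroannulation of 2-iodobenzoic acids with terminal alkynes to (Z)-3-ylidenephthalides. The one ring formed, the five-membered lactone, closes in the 5-exo-dig mode. No stereocentre is created; the Z geometry follows from anti addition and is of no consequence because step 8 removes the double bond. The selectivity needed is 5-exo over 6-endo closure (phthalide, not isocoumarin), which the free carboxylate under palladium–copper catalysis with Et3N in DMF is known to favour; the isocoumarin is the expected minor isomer and should be separable. The ring A aldehyde is hindered and non-enolisable and the benzyl ethers are inert, so both are spectators. Pent-1-yne boils at 40 °C, hence the sealed vessel and the excess.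

Step 8
Reactants: 15 4,6-bis(benzyloxy)-3-{[(1Z)-1-butylidene-6-methoxy-3-oxo-1,3-dihydro-2-benzofuran-4-yl]oxy}-2-pentylbenzaldehyde
Product: 16 methyl 2-[4,6-bis(benzyloxy)-3-formyl-2-pentylphenoxy]-4-methoxy-6-pentanoylbenzoate
Conditions: NaOMe (0.2 equiv), MeOH–THF, 0 °C; then AcOH
Reagents that add atoms: methanol CO
Why: Base-catalysed methanolysis of an enol lactone; methoxide adds to the lactone carbonyl, the ring opens to the ketone enolate, and protonation by the solvent gives the methyl ester and the pentanoyl ketone; the base is kept substoichiometric and cold because the Claisen-type rearrangement of ylidenephthalides to indane-1,3-diones needs excess base and heat.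

Step 9
Reactants: 16 methyl 2-[4,6-bis(benzyloxy)-3-formyl-2-pentylphenoxy]-4-methoxy-6-pentanoylbenzoate
Product: 17 4,6-bis(benzyloxy)-3-[5-methoxy-2-(methoxycarbonyl)-3-pentanoylphenoxy]-2-pentylbenzoic acid
Conditions: NaClO2, NaH2PO4, 2-methyl-2-butene, t-BuOH–THF–H2O, 0 °C to rt
Reagents that add atoms: sodium chlorite [Na+].[O-]Cl=O
Why: Pinnick oxidation; chlorous acid converts the hindered aryl aldehyde to the acid without touching the ketone, the ester or the benzyl ethers, and 2-methyl-2-butene traps hypochlorous acid so that the electron-rich rings are not chlorinated.

Step 10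
Reactants: 17 4,6-bis(benzyloxy)-3-[5-methoxy-2-(methoxycarbonyl)-3-pentanoylphenoxy]-2-pentylbenzoic acid
Product: 18 4,6-dihydroxy-3-[5-methoxy-2-(methoxycarbonyl)-3-pentanoylphenoxy]-2-pentylbenzoic acid (CNP0262789.0)
Conditions: H2 (1 atm), Pd/C (10%), EtOAc, rt
Reagents that add atoms: none
Why: Hydrogenolysis of benzyl aryl ethers; the C4 and C6 hydroxyls are freed under neutral conditions at room temperature, so the decarboxylation-prone acid never meets acid or heat, and the reaction is stopped once two equivalents of hydrogen are taken up so that the aryl ketone is not reduced.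

## Compound list

1 | olivetol (5-pentylbenzene-1,3-diol) | CCCCCc1cc(O)cc(O)c1 | starting material
2 | N-[(2,4-dihydroxy-6-pentylphenyl)methylidene]-N-methylmethanaminium chloride | CCCCCc1cc(O)cc(O)c1C=[N+](C)C.[Cl-] | intermediate
3 | 2,4-dihydroxy-6-pentylbenzaldehyde | CCCCCc1cc(O)cc(O)c1C=O | intermediate
4 | 2,4-bis(benzyloxy)-6-pentylbenzaldehyde | CCCCCc1cc(OCc2ccccc2)cc(OCc2ccccc2)c1C=O | intermediate
5 | 2,4-bis(benzyloxy)-6-pentylphenyl formate | CCCCCc1cc(OCc2ccccc2)cc(OCc2ccccc2)c1OC=O | intermediate
6 | 2,4-bis(benzyloxy)-6-pentylphenol | CCCCCc1cc(OCc2ccccc2)cc(OCc2ccccc2)c1O | intermediate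
7 | N-{[4,6-bis(benzyloxy)-3-hydroxy-2-pentylphenyl]methylidene}-N-methylmethanaminium chloride | CCCCCc1c(O)c(OCc2ccccc2)cc(OCc2ccccc2)c1C=[N+](C)C.[Cl-] | intermediate
8 | 4,6-bis(benzyloxy)-3-hydroxy-2-pentylbenzaldehyde | CCCCCc1c(O)c(OCc2ccccc2)cc(OCc2ccccc2)c1C=O | intermediate
9 | 4-methoxybenzoic acid | COc1ccc(C(=O)O)cc1 | starting material
10 | 2-iodo-4-methoxybenzoic acid | COc1ccc(C(=O)O)c(I)c1 | intermediate
11 | 2,6-diiodo-4-methoxybenzoic acid | COc1cc(I)c(C(=O)O)c(I)c1 | intermediate
12 | 2-[4,6-bis(benzyloxy)-3-formyl-2-pentylphenoxy]-6-iodo-4-methoxybenzoic acid | CCCCCc1c(Oc2cc(OC)cc(I)c2C(=O)O)c(OCc2ccccc2)cc(OCc2ccccc2)c1C=O | intermediate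
13 | pent-1-yne | CCCC#C | starting material
14 | 2-[4,6-bis(benzyloxy)-3-formyl-2-pentylphenoxy]-4-methoxy-6-(pent-1-yn-1-yl)benzoic acid | CCCC#Cc1cc(OC)cc(Oc2c(CCCCC)c(C=O)c(OCc3ccccc3)cc2OCc2ccccc2)c1C(=O)O | intermediate
15 | 4,6-bis(benzyloxy)-3-{[(1Z)-1-butylidene-6-methoxy-3-oxo-1,3-dihydro-2-benzofuran-4-yl]oxy}-2-pentylbenzaldehyde | CCC/C=C1\OC(=O)c2c(Oc3c(CCCCC)c(C=O)c(OCc4ccccc4)cc3OCc3ccccc3)cc(OC)cc12 | intermediate
16 | methyl 2-[4,6-bis(benzyloxy)-3-formyl-2-pentylphenoxy]-4-methoxy-6-pentanoylbenzoate | CCCCC(=O)c1cc(OC)cc(Oc2c(CCCCC)c(C=O)c(OCc3ccccc3)cc2OCc2ccccc2)c1C(=O)OC | intermediate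
17 | 4,6-bis(benzyloxy)-3-[5-methoxy-2-(methoxycarbonyl)-3-pentanoylphenoxy]-2-pentylbenzoic acid | CCCCC(=O)c1cc(OC)cc(Oc2c(CCCCC)c(C(=O)O)c(OCc3ccccc3)cc2OCc2ccccc2)c1C(=O)OC | intermediate
18 | 4,6-dihydroxy-3-[5-methoxy-2-(methoxycarbonyl)-3-pentanoylphenoxy]-2-pentylbenzoic acid (CNP0262789.0) | CCCCCc1c(Oc2cc(OC)cc(C(=O)CCCC)c2C(=O)OC)c(O)cc(O)c1C(=O)O | target

## Step count and least certain steps

Total: 10 steps. Longest linear sequence: 9 steps from olivetol 1 (steps 1 to 4 and 6 to 10); step 5 is a one-step branch that supplies ring B.

**Step 7 (key step).** The likeliest failure is closure in the 6-endo sense competing with the 5-exo closure, which after step 8 would put the ketone one carbon away from the ring; oxidative dimerisation or evaporative loss of the alkyne may also starve the coupling. The fallback gives up the cyclisation and builds the aryl ketone directly, so no closure regiochemistry arises. It sets out from 12. Alkylation of the carboxylate with MeI and KHCO3 in DMF gives methyl 2-[4,6-bis(benzyloxy)-3-formyl-2-pentylphenoxy]-6-iodo-4-methoxybenzoate F1. Insertion of zinc dust in the presence of LiCl in THF, a process that tolerates aldehydes and is eased by the ortho ester, gives the arylzinc iodide {3-[4,6-bis(benzyloxy)-3-formyl-2-pentylphenoxy]-5-methoxy-2-(methoxycarbonyl)phenyl}zinc iodide F2. Negishi acylation of F2 with pentanoyl chloride (CCCCC(Cl)=O) and catalytic Pd(PPh3)4 returns to the route at 16, bypassing 15 and step 8.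

**Step 6.** Substitution may not stop after one C–I bond (a second arylation, or reductive loss of the remaining iodine), and the hindered phenoxide may couple slowly. The fallback makes the two halogens different and sets out from 8. Commercial 2-bromo-4-methoxybenzoic acid (COc1ccc(C(=O)O)c(Br)c1) is iodinated at its single free ortho position under the step 5 conditions to 2-bromo-6-iodo-4-methoxybenzoic acid F3. Phenol 8 is coupled at the C–I bond only (CuI, picolinic acid, K3PO4, DMSO, 70 °C) to give 2-[4,6-bis(benzyloxy)-3-formyl-2-pentylphenoxy]-6-bromo-4-methoxybenzoic acid F4. Aromatic Finkelstein exchange on the sodium carboxylate (CuI, NaI, trans-N,N'-dimethylcyclohexane-1,2-diamine, dioxane, 110 °C) then turns C–Br into C–I and returns to the route at 12.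

**Step 5.** Undirected electrophilic iodination next to the methoxy group may compete with the directed reaction, or the reaction may stall after the first iodination. The fallback brings iodine in by halogen exchange, not C–H activation; it replaces starting material 9 and returns at 11. Commercial 3,5-dibromoanisole (COc1cc(Br)cc(Br)c1) is deprotonated between the two bromine atoms with lithium diisopropylamide in THF at −78 °C to (2,6-dibromo-4-methoxyphenyl)lithium F5. Carboxylation with CO2 and acidification give 2,6-dibromo-4-methoxybenzoic acid F6, and twofold aromatic Finkelstein exchange under the conditions named above gives 11.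

**Step 8.** The opened enolate may attack the newly formed ester (ring contraction to the indanedione), or the keto ester may re-close to the cyclic pseudo-ester during an acidic work-up. The fallback separates ring opening from ester formation and sets out from 15. LiOH in aqueous THF opens the lactone to 2-[4,6-bis(benzyloxy)-3-formyl-2-pentylphenoxy]-4-methoxy-6-pentanoylbenzoic acid F7, whose carboxylate cannot undergo the Claisen-type closure. Alkylation of that carboxylate with MeI and KHCO3 in DMF, which gives the open ester and not the pseudo-ester, returns to the route at 16.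

**Step 10.** Over-reduction of the aryl ketone, followed by lactonisation onto the neighbouring ester, may accompany debenzylation, and the product may decarboxylate if warmed during isolation. The fallback replaces hydrogenolysis by Lewis-acid debenzylation: from 17, BCl3 with pentamethylbenzene as benzyl cation scavenger in CH2Cl2 at −78 °C, then a cold aqueous quench, gives 18 directly without a new intermediate.

## Further compounds

F1 | step 7 | methyl 2-[4,6-bis(benzyloxy)-3-formyl-2-pentylphenoxy]-6-iodo-4-methoxybenzoate | CCCCCc1c(Oc2cc(OC)cc(I)c2C(=O)OC)c(OCc2ccccc2)cc(OCc2ccccc2)c1C=O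
F2 | step 7 | {3-[4,6-bis(benzyloxy)-3-formyl-2-pentylphenoxy]-5-methoxy-2-(methoxycarbonyl)phenyl}zinc iodide | CCCCCc1c(Oc2cc(OC)cc([Zn]I)c2C(=O)OC)c(OCc2ccccc2)cc(OCc2ccccc2)c1C=O
F3 | step 6 | 2-bromo-6-iodo-4-methoxybenzoic acid | COc1cc(Br)c(C(=O)O)c(I)c1
F4 | step 6 | 2-[4,6-bis(benzyloxy)-3-formyl-2-pentylphenoxy]-6-bromo-4-methoxybenzoic acid | CCCCCc1c(Oc2cc(OC)cc(Br)c2C(=O)O)c(OCc2ccccc2)cc(OCc2ccccc2)c1C=O
F5 | step 5 | (2,6-dibromo-4-methoxyphenyl)lithium | [Li]c1c(Br)cc(OC)cc1Br
F6 | step 5 | 2,6-dibromo-4-methoxybenzoic acid | COc1cc(Br)c(C(=O)O)c(Br)c1
F7 | step 8 | 2-[4,6-bis(benzyloxy)-3-formyl-2-pentylphenoxy]-4-methoxy-6-pentanoylbenzoic acid | CCCCC(=O)c1cc(OC)cc(Oc2c(CCCCC)c(C=O)c(OCc3ccccc3)cc2OCc2ccccc2)c1C(=O)O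
F0 | step 10 | none | none
A1 | alternative 1 | methyl 2-{[1-(2,2-dimethyl-4-oxo-4H-1,3-dioxin-6-yl)-2,4-dioxononan-3-yl]oxy}-4-methoxy-6-pentanoylbenzoate | CCCCCC(=O)C(Oc1cc(OC)cc(C(=O)CCCC)c1C(=O)OC)C(=O)CC1=CC(=O)OC(C)(C)O1
A2 | alternative 1 | methyl 2-[(7-hydroxy-2,2-dimethyl-4-oxo-5-pentyl-4H-1,3-benzodioxin-6-yl)oxy]-4-methoxy-6-pentanoylbenzoate | CCCCCc1c(Oc2cc(OC)cc(C(=O)CCCC)c2C(=O)OC)c(O)cc2OC(C)(C)OC(=O)c12
A3 | alternative 2 | methyl 2-{[4-(benzyloxy)-2-(trimethylsilyloxy)cyclohexa-1,3-dien-1-yl]oxy}-6-(2-butyl-1,3-dioxolan-2-yl)-4-methoxybenzoate | COC(=O)c1c(OC2=C(O[Si](C)(C)C)C=C(OCc3ccccc3)CC2)cc(OC)cc1C1(CCCC)OCCO1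
A4 | alternative 2 | benzyl oct-2-ynoate | CCCCCC#CC(=O)OCc1ccccc1
A5 | alternative 2 | benzyl 6-(benzyloxy)-3-[3-(2-butyl-1,3-dioxolan-2-yl)-5-methoxy-2-(methoxycarbonyl)phenoxy]-2-pentyl-4-(trimethylsilyloxy)benzoate | CCCCCc1c(Oc2cc(OC)cc(C3(CCCC)OCCO3)c2C(=O)OC)c(O[Si](C)(C)C)cc(OCc2ccccc2)c1C(=O)OCc1ccccc1
A6 | alternative 3 | benzyl 4,6-bis(benzyloxy)-3-[(4-methoxy-2-oxo-2H-pyran-6-yl)oxy]-2-pentylbenzoate | CCCCCc1c(Oc2cc(OC)cc(=O)o2)c(OCc2ccccc2)cc(OCc2ccccc2)c1C(=O)OCc1ccccc1
A7 | alternative 3 | methyl 3-(2-butyl-1,3-dioxolan-2-yl)prop-2-ynoate | CCCCC1(C#CC(=O)OC)OCCO1
A8 | alternative 3 | benzyl 2,4-bis(benzyloxy)-5-[3-(2-butyl-1,3-dioxolan-2-yl)-5-methoxy-2-(methoxycarbonyl)phenoxy]-6-pentylbenzoate | COC(=O)c1c(Oc2c(CCCCC)c(C(=O)OCc3ccccc3)c(OCc3ccccc3)cc2OCc2ccccc2)cc(OC)cc1C1(CCCC)OCCO1
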